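**Plan**
- Retrosynthesis: the three MOM ethers come off last; the C6'–H bond of ring A is traced back to a C–OTf and then a C–OH bond; the two aryl–CH2 bonds C3'–CH2 and C5'–CH2 are then cut, giving phloretin and two molecules of prenyl bromide.
- Forward: both prenyl chains are joined to ring A of phloretin first, in one flask. Three hydroxyls are then masked, the remaining chelated ortho-hydroxyl is triflated and reduced to C–H, and the masks are removed. No ring is formed.
- Enabling feature: C6' of ring A bears hydrogen in the target but oxygen in phloretin. With that oxygen in place, C3' and C5' are the only unsubstituted ring A carbons and are mirror-related through the C1'–C4' axis. The C2' and C6' hydroxyls are likewise equivalent, so deleting either gives the target pattern.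
- Stereochemistry: the target has no stereocentre and no stereogenic double bond (each prenyl olefin ends in two methyl groups), so nothing has to be controlled.

Key step: step 1

Assumption: with K2CO3 in acetone, MOMCl leaves exactly one of the two equivalent carbonyl-flanking hydroxyls free, because the survivor is locked in a hydrogen bond to the ketone, as is usual for simpler acylphloroglucinols. Primed locants refer to ring A (acyl group on C1'), unprimed locants to ring B.

**Route**

Step 1
Reactants: 1 phloretin; 2 prenyl bromide
Product: 4 3',5'-diprenylphloretin, via 3'-prenylphloretin 3 (not isolated)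
Conditions: 2 (2.05 equiv in all, slow addition), KOH (2.2 equiv, 1 M aq.), degassed H2O, 0 °C, Ar; mildly acidic work-up
Reagents that add atoms: prenyl bromide (second equivalent of 2), CC(C)=CCBr
Why: The acylphloroglucinol ring is a vinylogous acid and far more acidic than the ring B phenol, so with hydroxide limited to about one equivalent per alkylation it is the ring that stays ionised; its ambident phenoxide attacks the first equivalent of the soft allylic bromide by SN2 through carbon C3' to give a cyclohexadienone that re-aromatises at once by loss of the C3' proton to 3, and the same sequence at C5' with the second equivalent of 2 gives 4. The closest known reaction type is the base-mediated C-prenylation of acylphloroglucinols in protic media, the laboratory counterpart of aromatic prenyl transfer in hop acid biosynthesis. No ring closes and no stereocentre is created. The step needs C- over O-alkylation, which water secures by hydrogen bonding to the phenoxide oxygens, and ring A over ring B selectivity, which the acidity difference and the limited amount of base secure. Position selectivity comes from the substrate itself, since C3' and C5' are the only unsubstituted ring A carbons and are related by the mirror plane through C1' and C4'. Over-alkylation to a 3',3'-diprenyl dienone is held back by the stoichiometry of 2, the low temperature and the loss of aromaticity it would cost.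

Step 2
Reactants: 4 3',5'-diprenylphloretin
Product: 5 4,4',6'-tris-O-MOM-3',5'-diprenylphloretin (2'-OH free and chelated)
Conditions: MOMCl (3.5 equiv), K2CO3 (4 equiv), acetone, reflux, Ar
Reagents that add atoms: chloromethyl methyl ether (MOMCl, three equivalents incorporated), COCCl
Why: Williamson-type O-alkylation with the hard chloromethyl ether protects the ring B phenol, the 4'-hydroxyl and one ortho-hydroxyl, while the last ortho-hydroxyl is held unreactive by its hydrogen bond to the ketone under this weak-base regime.

Step 3
Reactants: 5 4,4',6'-tris-O-MOM-3',5'-diprenylphloretin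
Product: 6 2'-O-triflyl-4,4',6'-tris-O-MOM-3',5'-diprenylphloretin
Conditions: Tf2O (1.3 equiv), pyridine, CH2Cl2, 0 °C to rt
Reagents that add atoms: trifluoromethanesulfonic anhydride (Tf2O), O=S(=O)(OS(=O)(=O)C(F)(F)F)C(F)(F)F
Why: O-sulfonylation of the only free phenol with the most reactive triflating agent overcomes the chelation and the flanking prenyl group, and the pyridine buffer protects the MOM acetals and the prenyl olefins from triflic acid.

Step 4
Reactants: 6 2'-O-triflyl-4,4',6'-tris-O-MOM-3',5'-diprenylphloretin
Product: 7 tris-O-MOM gancaonin J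
Conditions: Pd(OAc)2 (10 mol %), 1,3-bis(diphenylphosphino)propane (dppp, 12 mol %), HCO2H (3 equiv), Et3N (4.5 equiv), DMF, 70 °C
Reagents that add atoms: none
Why: Palladium-catalysed formate reduction of an aryl triflate: zerovalent palladium inserts into the C–OTf bond, which the ortho acyl group activates, formate replaces triflate on palladium and loses CO2, and reductive elimination of the aryl palladium hydride forms the C–H bond, leaving ketone, acetals and trisubstituted olefins untouched.

Step 5
Reactants: 7 tris-O-MOM gancaonin J
Product: 8 gancaonin J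
Conditions: HCl (1.25 M in MeOH), 0 °C to rt
Reagents that add atoms: none
Why: Acid-catalysed transacetalisation to methanol cleaves all three aryl MOM ethers under dilute, cold conditions, where oxocarbenium formation should be much faster than protonation of the prenyl double bonds.

**Compound list**
1 | phloretin, 3-(4-hydroxyphenyl)-1-(2,4,6-trihydroxyphenyl)propan-1-one | O=C(CCc1ccc(O)cc1)c1c(O)cc(O)cc1O | starting material
2 | prenyl bromide, 1-bromo-3-methylbut-2-ene | CC(C)=CCBr | starting material
3 | 3'-prenylphloretin, 3-(4-hydroxyphenyl)-1-[2,4,6-trihydroxy-3-(3-methylbut-2-enyl)phenyl]propan-1-one | CC(C)=CCc1c(O)cc(O)c(C(=O)CCc2ccc(O)cc2)c1O | intermediate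
4 | 3',5'-diprenylphloretin, 3-(4-hydroxyphenyl)-1-[2,4,6-trihydroxy-3,5-bis(3-methylbut-2-enyl)phenyl]propan-1-one | CC(C)=CCc1c(O)c(CC=C(C)C)c(O)c(C(=O)CCc2ccc(O)cc2)c1O | intermediate
5 | 1-[2-hydroxy-4,6-bis(methoxymethoxy)-3,5-bis(3-methylbut-2-enyl)phenyl]-3-[4-(methoxymethoxy)phenyl]propan-1-one | CC(C)=CCc1c(OCOC)c(CC=C(C)C)c(OCOC)c(C(=O)CCc2ccc(OCOC)cc2)c1O | intermediate
6 | 2-{3-[4-(methoxymethoxy)phenyl]propanoyl}-3,5-bis(methoxymethoxy)-4,6-bis(3-methylbut-2-enyl)phenyl trifluoromethanesulfonate | CC(C)=CCc1c(OCOC)c(CC=C(C)C)c(OCOC)c(C(=O)CCc2ccc(OCOC)cc2)c1OS(=O)(=O)C(F)(F)F | intermediate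
7 | 1-[2,4-bis(methoxymethoxy)-3,5-bis(3-methylbut-2-enyl)phenyl]-3-[4-(methoxymethoxy)phenyl]propan-1-one | CC(C)=CCc1cc(C(=O)CCc2ccc(OCOC)cc2)c(OCOC)c(CC=C(C)C)c1OCOC | intermediate
8 | gancaonin J, 1-[2,4-dihydroxy-3,5-bis(3-methylbut-2-enyl)phenyl]-3-(4-hydroxyphenyl)propan-1-one | CC(C)=CCc1cc(C(=O)CCc2ccc(O)cc2)c(O)c(CC=C(C)C)c1O | target

**Count**
Total steps: 5. Longest linear sequence: 5 steps (1 → 4 → 5 → 6 → 7 → 8).

**Steps most likely to fail, with fallbacks**

Step 1. The one-pot double alkylation may be eroded by O-prenylation of the ring B phenol, by O-alkylation on ring A, and by a third, dearomatising alkylation at an already substituted carbon. The fallback makes the two C–C bonds one at a time under aprotic amidine conditions. Compound 1 is treated with one equivalent of 2 and DBU in THF at room temperature, which should stop at the mono-C-prenyl stage. The resulting 3'-prenylphloretin 3 is isolated and purified, and a second pass with one more equivalent of 2 and DBU in THF converts it into 4, where the route is rejoined. This detour makes no compound outside the list (F0).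

Step 4. Oxidative addition at the doubly ortho-substituted carbon may be slow, so that S–O cleavage of the triflate by the formate/amine medium returns phenol 5. The fallback changes the leaving group. Compound 5 is deprotonated with NaH in THF at 0 °C and treated with nonafluorobutanesulfonyl fluoride. This should give the aryl nonaflate, 2-{3-[4-(methoxymethoxy)phenyl]propanoyl}-3,5-bis(methoxymethoxy)-4,6-bis(3-methylbut-2-enyl)phenyl nonafluorobutane-1-sulfonate F1, which resists S–O cleavage far better. Reduction of F1 with Pd(OAc)2, dppp, HCO2H and Et3N in DMF at 80 °C then returns to 7.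

Step 5. The acid that cleaves the acetals may also protonate the prenyl double bonds, after which the neighbouring phenols close onto the tertiary cations to form 2,2-dimethylchromans. The fallback avoids acid altogether by carrying fluoride-labile silyl ethers. Compound 4 with TBSCl and imidazole in DMF should give the tris-silyl ether with the chelated hydroxyl free, 1-[2,4-bis(tert-butyldimethylsilyloxy)-6-hydroxy-3,5-bis(3-methylbut-2-enyl)phenyl]-3-[4-(tert-butyldimethylsilyloxy)phenyl]propan-1-one F2. Tf2O and pyridine in CH2Cl2 convert it into the aryl triflate, 3,5-bis(tert-butyldimethylsilyloxy)-2-{3-[4-(tert-butyldimethylsilyloxy)phenyl]propanoyl}-4,6-bis(3-methylbut-2-enyl)phenyl trifluoromethanesulfonate F3. Reduction with Pd(OAc)2, dppp, HCO2H and Et3N in DMF gives 1-[2,4-bis(tert-butyldimethylsilyloxy)-3,5-bis(3-methylbut-2-enyl)phenyl]-3-[4-(tert-butyldimethylsilyloxy)phenyl]propan-1-one F4. Tetrabutylammonium fluoride buffered with acetic acid in THF at 0 °C then removes the three silyl groups and arrives at 8.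

**Further compounds**
F0 | step 1 | none | none
F1 | step 4 | 2-{3-[4-(methoxymethoxy)phenyl]propanoyl}-3,5-bis(methoxymethoxy)-4,6-bis(3-methylbut-2-enyl)phenyl nonafluorobutane-1-sulfonate | CC(C)=CCc1c(OCOC)c(CC=C(C)C)c(OCOC)c(C(=O)CCc2ccc(OCOC)cc2)c1OS(=O)(=O)C(F)(F)C(F)(F)C(F)(F)C(F)(F)F
F2 | step 5 | 1-[2,4-bis(tert-butyldimethylsilyloxy)-6-hydroxy-3,5-bis(3-methylbut-2-enyl)phenyl]-3-[4-(tert-butyldimethylsilyloxy)phenyl]propan-1-one | CC(C)=CCc1c(O[Si](C)(C)C(C)(C)C)c(CC=C(C)C)c(O[Si](C)(C)C(C)(C)C)c(C(=O)CCc2ccc(O[Si](C)(C)C(C)(C)C)cc2)c1O
F3 | step 5 | 3,5-bis(tert-butyldimethylsilyloxy)-2-{3-[4-(tert-butyldimethylsilyloxy)phenyl]propanoyl}-4,6-bis(3-methylbut-2-enyl)phenyl trifluoromethanesulfonate | CC(C)=CCc1c(O[Si](C)(C)C(C)(C)C)c(CC=C(C)C)c(O[Si](C)(C)C(C)(C)C)c(C(=O)CCc2ccc(O[Si](C)(C)C(C)(C)C)cc2)c1OS(=O)(=O)C(F)(F)F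
F4 | step 5 | 1-[2,4-bis(tert-butyldimethylsilyloxy)-3,5-bis(3-methylbut-2-enyl)phenyl]-3-[4-(tert-butyldimethylsilyloxy)phenyl]propan-1-one | CC(C)=CCc1cc(C(=O)CCc2ccc(O[Si](C)(C)C(C)(C)C)cc2)c(O[Si](C)(C)C(C)(C)C)c(CC=C(C)C)c1O[Si](C)(C)C(C)(C)C
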